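**Retrosynthetic overview**
- The 5α-hydroxyl and the 4(15)-methylene are introduced last by a singlet-oxygen ene reaction on a Δ4 alkene; the 3β-angelate and 8β-acetate come from face-selective reductions of C3 and C8 ketones.
- Key C7–C11 bond: C7 of an unprotected bicyclic 3,8-enedione (as its C8 enamine) is joined to C11 of methyl (E)-3-nitroacrylate. The nitro group makes the ester α-carbon the acceptor (an acrylate α-cation equivalent), and loss of HNO2 then gives the α-methylene ester directly.
- The enedione comes from an asymmetric Robinson annulation of 7-methyl-1,4-dioxaspiro[4.5]decan-8-one with ethyl vinyl ketone through a chiral imine, which sets C10.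
- Ring order: ring B is bought, ring A is closed in step 2; C10 then controls C7, C8, C3 and C5.

Assumption: names use eudesmane numbering, with β meaning the face of the C10 methyl and α the opposite face; compound 1 is bought as the racemate.

**Step 1**
Reactants: 1 7-methyl-1,4-dioxaspiro[4.5]decan-8-one (racemic); 2 (R)-1-phenylethylamine; 3 pent-1-en-3-one (ethyl vinyl ketone)
Product: 6 (7R)-7-methyl-7-(3-oxopentyl)-1,4-dioxaspiro[4.5]decan-8-one, via imine 4 (not isolated), via adduct imine 5 (not isolated)
Conditions: 2 (1.0 equiv), PhMe, reflux, Dean–Stark; then 3 (1.5 equiv), THF, 40 °C, 3 d; then 10% aq. AcOH, rt, 1 h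
Reagents that add atoms: water, O
Why: d'Angelo deracemising Michael addition: the more substituted secondary enamine tautomer of 4 adds to 3 through a compact aza-ene-like transition state on the face anti to the phenyl group, which with the (R)-amine gives the (R) quaternary centre (future C10, about 90% ee), and mild hydrolysis returns the amine while the dioxolane survives.

**Step 2**
Reactants: 6 (7R)-7-methyl-7-(3-oxopentyl)-1,4-dioxaspiro[4.5]decan-8-one
Product: 8 (4aR)-1,4a-dimethyl-4,4a,7,8-tetrahydronaphthalene-2,6(3H,5H)-dione, via enone ketal 7 (not isolated)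
Conditions: NaOMe (1.2 equiv), MeOH, 60 °C; then 3 M aq. HCl, rt, 2 h; recrystallise
Reagents that add atoms: water, O
Why: Second stage of a Robinson annulation (intramolecular aldol condensation of the ethyl ketone onto the ring ketone, closing ring A) followed by acid hydrolysis of the dioxolane; no stereocentre is formed, the quaternary centre cannot epimerise, and recrystallisation of 8 raises the ee.

**Step 3**
Reactants: 9 methyl acrylate
Product: 11 methyl (E)-3-nitroacrylate, via iodo nitro ester 10 (not isolated)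
Conditions: N2O4, I2, Et2O, 0 °C; then NaOAc, Et2O, 0 °C
Reagents that add atoms: dinitrogen tetroxide, O=[N+]([O-])[N+](=O)[O-]
Why: Radical iodonitration of the acrylate (NO2 on the terminal carbon, iodine on the α-carbon) followed by acetate-mediated loss of HI gives the E nitroalkene, a known two-stage preparation.

**Step 4**
Reactants: 8 (4aR)-1,4a-dimethyl-4,4a,7,8-tetrahydronaphthalene-2,6(3H,5H)-dione; 11 methyl (E)-3-nitroacrylate; 12 pyrrolidine
Product: 16 methyl 3,8-dioxoeudesma-4,11(13)-dien-12-oate (7β side chain), via enamine 13 (not isolated), via adduct enamine 14 (not isolated), via nitro keto ester 15 (not isolated)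
Conditions: 12 (1.2 equiv), MgSO4, PhH, rt, then evaporate; 11 (1.05 equiv), Et2O, −78 → 0 °C; aq. AcOH–NaOAc buffer, rt; then DBU (1.2 equiv), CH2Cl2, 0 °C, AcOH quench
Reagents that add atoms: water, O
Why: Stork enamine Michael addition followed by E1cB loss of nitrous acid: the unhindered saturated C8 ketone should condense with pyrrolidine faster than the conjugated, tetrasubstituted C3 enone and on the C7 side (C9 is neopentyl), the enamine carbon C7 attacks the nitroacrylate at the carbon next to the ester because the nitro group is the stronger acceptor, so C11 acts as an acrylate α-cation and two normally nucleophilic α-carbons are joined, and DBU both expels nitrite and equilibrates C7, which after axial protonation carries the side chain equatorial (7β, cis to the C10 methyl).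

**Step 5**
Reactants: 16 methyl 3,8-dioxoeudesma-4,11(13)-dien-12-oate
Product: 18 methyl 8β-acetoxy-3-oxoeudesma-4,11(13)-dien-12-oate, via aluminate 17 (not isolated)
Conditions: LiAlH(OtBu)3 (1.2 equiv), THF, −78 → −40 °C; then Ac2O (6 equiv), pyridine, 4-(dimethylamino)pyridine (cat.), −40 → 0 °C; aq. potassium sodium tartrate work-up
Reagents that add atoms: acetic anhydride, CC(=O)OC(C)=O
Why: Diastereoselective hydride reduction with in-situ O-acylation: the bulky aluminohydride reduces the saturated C8 ketone faster than the hindered enone or the esters and attacks from the α face, away from the syn-axial C10 methyl, giving the axial 8β alkoxide cis to the C7 side chain, which is acetylated as the aluminate before it can close onto the C12 ester.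

**Step 6**
Reactants: 18 methyl 8β-acetoxy-3-oxoeudesma-4,11(13)-dien-12-oate
Product: 19 methyl 8β-acetoxy-3β-hydroxyeudesma-4,11(13)-dien-12-oate
Conditions: NaBH4 (1.0 equiv), CeCl3·7H2O (1.1 equiv), MeOH, −78 °C, 30 min
Reagents that add atoms: none
Why: Luche reduction: CeCl3-activated 1,2-hydride delivery to the enone from the α face (axial attack anti to the C10 methyl) gives the pseudo-equatorial 3β allylic alcohol without touching the acrylate, acetate or methyl ester at −78 °C.

**Step 7**
Reactants: 19 methyl 8β-acetoxy-3β-hydroxyeudesma-4,11(13)-dien-12-oate; 20 angelic acid ((Z)-2-methylbut-2-enoic acid)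
Product: 22 methyl 8β-acetoxy-3β-angeloyloxyeudesma-4,11(13)-dien-12-oate, via mixed anhydride 21 (not isolated)
Conditions: 20 (3 equiv), 2,4,6-trichlorobenzoyl chloride (3 equiv), Et3N, PhMe, rt, 2 h; then 19, PhMe, 80 °C
Reagents that add atoms: none
Why: Yamaguchi esterification through the mixed anhydride 21 without a nucleophilic amine catalyst, conditions under which the Z (angelate) geometry is kept; the C3–O bond is not broken, so the 3β configuration is retained.

**Step 8**
Reactants: 22 methyl 8β-acetoxy-3β-angeloyloxyeudesma-4,11(13)-dien-12-oate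
Product: 24 methyl 8β-acetoxy-3β-angeloyloxy-5α-hydroxyeudesma-4(15),11(13)-dien-12-oate (CNP0179024.1), via hydroperoxide 23 (not isolated)
Conditions: O2, 5,10,15,20-tetraphenylporphyrin (cat.), hν (white LED), CH2Cl2, 0 °C; then PPh3, 0 °C → rt
Reagents that add atoms: oxygen, O=O
Why: Schenck ene reaction of singlet oxygen then phosphine reduction: oxygen attacks the tetrasubstituted alkene on the α face (anti to the C10 methyl and both β esters), takes a hydrogen from the C15 methyl (H6α lies in the alkene plane and H3α is deactivated by its geminal ester) and bonds to C5, giving the 5α-hydroperoxide with the 4(15) methylene; PPh3 cleaves the O–O bond with retention at C5.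

**Compound list**
1 | 7-methyl-1,4-dioxaspiro[4.5]decan-8-one (racemic) | CC1CC2(CCC1=O)OCCO2 | starting material
2 | (R)-1-phenylethylamine | C[C@@H](N)c1ccccc1 | starting material
3 | pent-1-en-3-one (ethyl vinyl ketone) | CCC(=O)C=C | starting material
4 | N-[(1R)-1-phenylethyl] imine of 1 (C7 epimers, in equilibrium with the secondary enamine) | CC1CC2(CCC1=N[C@H](C)c3ccccc3)OCCO2 | intermediate
5 | N-[(1R)-1-phenylethyl] imine of (7R)-7-methyl-7-(3-oxopentyl)-1,4-dioxaspiro[4.5]decan-8-one | CCC(=O)CC[C@]1(C)CC2(CCC1=N[C@H](C)c3ccccc3)OCCO2 | intermediate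
6 | (7R)-7-methyl-7-(3-oxopentyl)-1,4-dioxaspiro[4.5]decan-8-one | CCC(=O)CC[C@]1(C)CC2(CCC1=O)OCCO2 | intermediate
7 | 8,8-ethylenedioxy-11,12,13-trinoreudesm-4-en-3-one (10β-Me; the C8 mono-ketal of 8) | O=C1CC[C@]2(C)CC3(CCC2=C1C)OCCO3 | intermediate
8 | (4aR)-1,4a-dimethyl-4,4a,7,8-tetrahydronaphthalene-2,6(3H,5H)-dione (11,12,13-trinoreudesm-4-ene-3,8-dione) | O=C1CCC2=C(C)C(=O)CC[C@]2(C)C1 | intermediate
9 | methyl acrylate | C=CC(=O)OC | starting material
10 | methyl 2-iodo-3-nitropropanoate (racemic) | COC(=O)C(I)C[N+](=O)[O-] | intermediate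
11 | methyl (E)-3-nitroacrylate | COC(=O)/C=C/[N+](=O)[O-] | intermediate
12 | pyrrolidine | C1CCNC1 | starting material
13 | 8-(pyrrolidin-1-yl)-11,12,13-trinoreudesma-4,7-dien-3-one (C8 enamine of 8) | C1CCN(C1)C1=CCC2=C(C)C(=O)CC[C@]2(C)C1 | intermediate
14 | methyl 13-nitro-3-oxo-8-(pyrrolidin-1-yl)eudesma-4,8-dien-12-oate (C7/C11 epimers) | COC(=O)C(C[N+](=O)[O-])C1CC2=C(C)C(=O)CC[C@]2(C)C=C1N3CCCC3 | intermediate
15 | methyl 13-nitro-3,8-dioxoeudesm-4-en-12-oate (C7/C11 epimers) | COC(=O)C(C[N+](=O)[O-])C1CC2=C(C)C(=O)CC[C@]2(C)CC1=O | intermediate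
16 | methyl 3,8-dioxoeudesma-4,11(13)-dien-12-oate (7β side chain, 7α-H, 10β-Me) | C=C(C(=O)OC)[C@H]1CC2=C(C)C(=O)CC[C@]2(C)CC1=O | intermediate
17 | lithium tri-tert-butoxyaluminate of the 8β-alkoxide from 16 (7β side chain, 10β-Me) | C=C(C(=O)OC)[C@H]1CC2=C(C)C(=O)CC[C@]2(C)C[C@H]1O[Al-](OC(C)(C)C)(OC(C)(C)C)OC(C)(C)C.[Li+] | intermediate
18 | methyl 8β-acetoxy-3-oxoeudesma-4,11(13)-dien-12-oate | C=C(C(=O)OC)[C@H]1CC2=C(C)C(=O)CC[C@]2(C)C[C@H]1OC(C)=O | intermediate
19 | methyl 8β-acetoxy-3β-hydroxyeudesma-4,11(13)-dien-12-oate | C=C(C(=O)OC)[C@H]1CC2=C(C)[C@@H](O)CC[C@]2(C)C[C@H]1OC(C)=O | intermediate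
20 | angelic acid ((Z)-2-methylbut-2-enoic acid) | C/C=C(/C)C(=O)O | starting material
21 | angelic 2,4,6-trichlorobenzoic anhydride | C/C=C(/C)C(=O)OC(=O)c1c(Cl)cc(Cl)cc1Cl | intermediate
22 | methyl 8β-acetoxy-3β-angeloyloxyeudesma-4,11(13)-dien-12-oate | C=C(C(=O)OC)[C@H]1CC2=C(C)[C@@H](OC(=O)/C(C)=C\C)CC[C@]2(C)C[C@H]1OC(C)=O | intermediate
23 | methyl 8β-acetoxy-3β-angeloyloxy-5α-hydroperoxyeudesma-4(15),11(13)-dien-12-oate | C=C(C(=O)OC)[C@H]1C[C@@]2(OO)C(=C)[C@@H](OC(=O)/C(C)=C\C)CC[C@]2(C)C[C@H]1OC(C)=O | intermediate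
24 | methyl 8β-acetoxy-3β-angeloyloxy-5α-hydroxyeudesma-4(15),11(13)-dien-12-oate (CNP0179024.1) | C=C(C(=O)OC)[C@H]1C[C@@]2(O)C(=C)[C@@H](OC(=O)/C(C)=C\C)CC[C@]2(C)C[C@H]1OC(C)=O | target

**Totals**
Total step count: 8. Longest linear sequence: 7 (steps 1, 2, 4, 5, 6, 7, 8; step 3 prepares the nitroacrylate).

**Three steps most likely to fail**

Step 4. The risks are enamine formation at C8 in the presence of the free C3 enone, and the C7 epimer ratio. Fallback, setting out from 7 (isolated by leaving out the HCl stage of step 2) and coming back at 22: the C3 carbonyl is dealt with first, so that the C8 ketone is the only enolisable carbonyl when the nitroacrylate is introduced. NaBH4 with CeCl3·7H2O (MeOH, −78 °C) gives the 3β-allylic alcohol ketal F1. Esterification with 20 as in step 7 gives the angelate ketal F2. Pyridinium p-toluenesulfonate in wet acetone (50 °C) unmasks the 8-ketone F3. LiN(SiMe3)2 (THF, −78 °C) deprotonates the less hindered C7 and the lithium enolate adds to 11 to give the nitro keto ester F4. DBU removes nitrous acid and equilibrates C7 to give the keto acrylate F5. LiAlH(OtBu)3 followed by Ac2O and pyridine, as in step 5, then gives 22, and step 8 follows.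

Step 5. The risks are ring closure of the 8β-alkoxide onto the C12 ester before it is acetylated, and the 8β/8α ratio. Fallback, setting out from 16 and coming back at 18: the lactone is made on purpose and used as a purification handle. NaBH4 (MeOH–CH2Cl2, −78 °C, ketone-selective) gives the hydroxy ester F6. Camphorsulfonic acid (cat., CH2Cl2) closes it to the cis-fused 8β,12-lactone F7, which is separated from any 8α-derived material by crystallisation. LiOH (THF–H2O, 0 °C) opens the lactone to the lithium hydroxy carboxylate F8. After evaporation, MeI in DMF re-forms F6 under non-acidic conditions, and Ac2O, pyridine and 4-(dimethylamino)pyridine added to the same flask give 18.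

Step 8. The risks are the regio- and face-selectivity of the ene reaction. Fallback, setting out from 22 and coming back at 24: m-chloroperbenzoic acid (NaHCO3, CH2Cl2, 0 °C) epoxidises the electron-rich tetrasubstituted alkene from the α face, the angelate and acrylate alkenes being electron-poor, to give the 4α,5α-epoxide F9. Cp2TiCl (trivalent titanium, made from Cp2TiCl2 and Mn dust in THF, 2.2 equiv, rt) opens the epoxide homolytically at C4–O, and the C4 radical loses a hydrogen from the C15 methyl to give 24 after aqueous work-up. Cleavage at C5–O is a possible competing path and would give the 4α-hydroxy-Δ5 isomer.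

**Further compounds**
F1 | step 4 | 8,8-ethylenedioxy-11,12,13-trinoreudesm-4-en-3β-ol | C1CC2=C(C)[C@@H](O)CC[C@]2(C)CC13OCCO3
F2 | step 4 | 3β-angeloyloxy-8,8-ethylenedioxy-11,12,13-trinoreudesm-4-ene | C1CC2=C(C)[C@@H](OC(=O)/C(C)=C\C)CC[C@]2(C)CC13OCCO3
F3 | step 4 | 3β-angeloyloxy-11,12,13-trinoreudesm-4-en-8-one | O=C1CCC2=C(C)[C@@H](OC(=O)/C(C)=C\C)CC[C@]2(C)C1
F4 | step 4 | methyl 3β-angeloyloxy-13-nitro-8-oxoeudesm-4-en-12-oate (C7/C11 epimers) | COC(=O)C(C[N+](=O)[O-])C1CC2=C(C)[C@@H](OC(=O)/C(C)=C\C)CC[C@]2(C)CC1=O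
F5 | step 4 | methyl 3β-angeloyloxy-8-oxoeudesma-4,11(13)-dien-12-oate (7β side chain) | C=C(C(=O)OC)[C@H]1CC2=C(C)[C@@H](OC(=O)/C(C)=C\C)CC[C@]2(C)CC1=O
F6 | step 5 | methyl 8β-hydroxy-3-oxoeudesma-4,11(13)-dien-12-oate | C=C(C(=O)OC)[C@H]1CC2=C(C)C(=O)CC[C@]2(C)C[C@H]1O
F7 | step 5 | 3-oxoeudesma-4,11(13)-dien-8β,12-olide | C=C(C3=O)[C@H]1CC2=C(C)C(=O)CC[C@]2(C)C[C@H]1O3
F8 | step 5 | lithium 8β-hydroxy-3-oxoeudesma-4,11(13)-dien-12-oate | [Li+].C=C(C(=O)[O-])[C@H]1CC2=C(C)C(=O)CC[C@]2(C)C[C@H]1O
F9 | step 8 | methyl 8β-acetoxy-3β-angeloyloxy-4α,5α-epoxyeudesm-11(13)-en-12-oate | C=C(C(=O)OC)[C@H]1C[C@@]2(O3)[C@@]3(C)[C@@H](OC(=O)/C(C)=C\C)CC[C@]2(C)C[C@H]1OC(C)=O
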